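**Strategy.** The oxolane ring (O1, C2 aryl, C3 CH2OH, C4 carbinol arm, C5) is cut at O1–C2 and C3–C4. This exposes an enal, whose β-carbon is the benzylic ether carbon C2 and whose α-carbon is C3, and a three-atom O1–C5–C4 unit in which C4 is an allyl terminus; the CH(OH)Ar arm on C4 is treated as a masked 1-arylvinyl group. The key step is a cooperative amine/palladium formal [3+2] cycloaddition: strain-driven opening of a racemic 2-(1-arylvinyl)oxirane gives a zwitterionic π-allylpalladium alkoxide that adds to the chiral iminium ion of 3,4,5-trimethoxycinnamaldehyde and closes the ring, setting C2, C3 and C4. Ozonolysis and a Felkin-controlled reduction finish the target.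

Key step: step 2

Remarks: the carbinol carbon on C4 is called C7'. Buta-2,3-dien-1-ol is taken to be a catalogue compound. In the SMILES of the palladium intermediates 3, 6 and 8 the allyl group is drawn in its η1 form and the phosphine ligands are left out.

Step 1
Reactants: 1 4-iodo-1,2-dimethoxybenzene; 2 buta-2,3-dien-1-ol
Product: 4 2-[1-(3,4-dimethoxyphenyl)ethenyl]oxirane (racemic), via hydroxyallylpalladium iodide 3 (not isolated)
Conditions: Pd(PPh3)4 (5 mol %), K2CO3 (2 equiv), DMF, 60 °C
Reagents that add atoms: none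
Why: Known palladium-catalysed insertion–cyclisation of 2,3-allenols with aryl halides: oxidative addition of zerovalent palladium to the C–I bond and carbopalladation of the allene at its central carbon give the 2-aryl-π-allylpalladium iodide 3 with its hydroxyl still free, and carbonate-assisted attack of that oxygen on the neighbouring allyl terminus closes the oxirane 3-exo; the stereocentre of 4 needs no control because it is erased when 4 is re-ionised in step 2.

Step 2
Reactants: 4 2-[1-(3,4-dimethoxyphenyl)ethenyl]oxirane (racemic, 1.5 equiv); 5 (E)-3-(3,4,5-trimethoxyphenyl)prop-2-enal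
Product: 10 [(2R,3S,4S)-4-[1-(3,4-dimethoxyphenyl)ethenyl]-2-(3,4,5-trimethoxyphenyl)oxolan-3-yl]methanol, via allylpalladium alkoxide 6 (not isolated), via iminium ion 7 (not isolated), via enamine 8 (not isolated), via aldehyde 9 (not isolated)
Conditions: Pd(PPh3)4 (5 mol %), (R)-α,α-diphenylprolinol trimethylsilyl ether (20 mol %), PhCO2H (20 mol %), THF, rt; then MeOH, NaBH4, 0 °C
Reagents that add atoms: none
Why: Proposed new method: zerovalent palladium opens the strained vinyl epoxide 4 to the zwitterionic 2-aryl-π-allylpalladium alkoxide 6 while the amine converts 5 into iminium ion 7; the oxygen of 6 adds to the β-carbon of 7 (oxa-Michael, O1–C2 bond) and the α-carbon of the resulting enamine 8 alkylates the tethered allyl terminus (C3–C4 bond), after which hydrolysis releases aldehyde 9 and both catalysts and NaBH4 reduces 9 to 10 in the same flask. The closest known reactions are the amine/palladium formal [3+2] cycloadditions of vinylcyclopropanes and vinylaziridines with enals, the palladium-catalysed [3+2] cycloaddition of vinyl oxiranes with doubly activated alkenes and the amine/palladium oxa-Michael/carbocyclisation of propargylic alcohols with enals; an oxygen zwitterion from a vinyl epoxide has, as far as is known, not been paired with iminium/enamine activation. The oxolane closes by a 5-exo-trig allylic alkylation at the internal allyl terminus, the 7-endo alternative at the CH2 terminus being disfavoured. C2 is set by the (R)-diarylprolinol silyl ether, whose bulky group shields one face of the E-iminium ion so that oxygen adds to the open face; C3 follows because the enamine is alkylated on the same open face, which places formyl trans to the C2 aryl group; C4 is set in the closing transition state, where the arylvinyl group avoids the formyl group (3,4-trans), and this centre becomes α to the ketone in 12 and is therefore correctable. The oxa-Michael addition is reversible, so the step needs ring closure of the matched enamine to outrun re-closure of 6 to the epoxide (harmless) and N-allylation of the amine, which the steric bulk of the catalyst and the acid co-catalyst should secure.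

Step 3
Reactants: 10 [(2R,3S,4S)-4-[1-(3,4-dimethoxyphenyl)ethenyl]-2-(3,4,5-trimethoxyphenyl)oxolan-3-yl]methanol
Product: 12 (3,4-dimethoxyphenyl)[(3R,4S,5R)-4-(hydroxymethyl)-5-(3,4,5-trimethoxyphenyl)oxolan-3-yl]methanone, via ozonide 11 (not isolated)
Conditions: O3, CH2Cl2, −78 °C (indicator dye end point); then Me2S, −78 °C to rt
Reagents that add atoms: ozone, [O-][O+]=O
Why: Criegee ozonolysis should cleave the electron-rich 1,1-disubstituted alkene far faster than ozone attacks the methoxyarenes, reductive cleavage of ozonide 11 leaves the aryl ketone, and C4, now α to the carbonyl, already holds the thermodynamically preferred trans,trans arrangement so that no stereocentre should be lost.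

Step 4
Reactants: 12 (3,4-dimethoxyphenyl)[(3R,4S,5R)-4-(hydroxymethyl)-5-(3,4,5-trimethoxyphenyl)oxolan-3-yl]methanone
Product: 13 (S)-(3,4-dimethoxyphenyl)[(3R,4S,5R)-4-(hydroxymethyl)-5-(3,4,5-trimethoxyphenyl)oxolan-3-yl]methanol
Conditions: LiBH(s-Bu)3 (L-Selectride, 2.5 equiv), THF, −78 °C; then H2O
Reagents that add atoms: none
Why: Substrate-controlled ketone reduction under the Felkin–Anh model, which lithium chelation between the carbonyl and the ring oxygen would reinforce: with the larger ring branch C3 anti to the bulky hydride and the carbonyl oxygen near C5, hydride should enter past the C4 hydrogen and set the (S) carbinol centre.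

**Compound list**

1 | 4-iodo-1,2-dimethoxybenzene | COc1ccc(I)cc1OC | starting material
2 | buta-2,3-dien-1-ol | OCC=C=C | starting material
3 | iodo[2-(3,4-dimethoxyphenyl)-4-hydroxybut-2-en-1-yl]palladium, the η1 form of the π-allyl complex of divalent palladium (not isolated) | OCC=C(C[Pd]I)c1ccc(OC)c(OC)c1 | intermediate
4 | 2-[1-(3,4-dimethoxyphenyl)ethenyl]oxirane (racemic) | COc1ccc(C(=C)C2CO2)cc1OC | intermediate
5 | (E)-3-(3,4,5-trimethoxyphenyl)prop-2-enal | COc1cc(/C=C/C=O)cc(OC)c1OC | starting material
6 | zwitterionic [2-(3,4-dimethoxyphenyl)-4-oxidobut-2-en-1-yl]palladium cation, the η1 form of the π-allyl complex of divalent palladium (not isolated) | [O-]CC=C(C[Pd+])c1ccc(OC)c(OC)c1 | intermediate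
7 | (R)-2-[diphenyl(trimethylsilyloxy)methyl]-1-[(2E)-3-(3,4,5-trimethoxyphenyl)prop-2-en-1-ylidene]pyrrolidinium benzoate (not isolated) | C[Si](C)(C)OC(c1ccccc1)(c1ccccc1)[C@H]1CCC[N+]1=C/C=C/c1cc(OC)c(OC)c(OC)c1.[O-]C(=O)c1ccccc1 | intermediate
8 | (R)-2-[diphenyl(trimethylsilyloxy)methyl]-1-[(1E,3R)-3-{[3-(3,4-dimethoxyphenyl)-4-palladiobut-2-en-1-yl]oxy}-3-(3,4,5-trimethoxyphenyl)prop-1-en-1-yl]pyrrolidine, cationic at palladium, benzoate counter-ion (not isolated) | C[Si](C)(C)OC(c1ccccc1)(c1ccccc1)[C@H]1CCCN1/C=C/[C@@H](OCC=C(C[Pd+])c1ccc(OC)c(OC)c1)c1cc(OC)c(OC)c(OC)c1.[O-]C(=O)c1ccccc1 | intermediate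
9 | (2R,3R,4S)-4-[1-(3,4-dimethoxyphenyl)ethenyl]-2-(3,4,5-trimethoxyphenyl)oxolane-3-carbaldehyde (not isolated) | COc1ccc(C(=C)[C@H]2CO[C@@H](c3cc(OC)c(OC)c(OC)c3)[C@@H]2C=O)cc1OC | intermediate
10 | [(2R,3S,4S)-4-[1-(3,4-dimethoxyphenyl)ethenyl]-2-(3,4,5-trimethoxyphenyl)oxolan-3-yl]methanol | COc1ccc(C(=C)[C@H]2CO[C@@H](c3cc(OC)c(OC)c(OC)c3)[C@@H]2CO)cc1OC | intermediate
11 | [(2R,3S,4R)-4-[3-(3,4-dimethoxyphenyl)-1,2,4-trioxolan-3-yl]-2-(3,4,5-trimethoxyphenyl)oxolan-3-yl]methanol, mixture at the trioxolane carbon (not isolated) | COc1ccc(C2(OCOO2)[C@H]2CO[C@@H](c3cc(OC)c(OC)c(OC)c3)[C@@H]2CO)cc1OC | intermediate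
12 | (3,4-dimethoxyphenyl)[(3R,4S,5R)-4-(hydroxymethyl)-5-(3,4,5-trimethoxyphenyl)oxolan-3-yl]methanone | COc1ccc(C(=O)[C@H]2CO[C@@H](c3cc(OC)c(OC)c(OC)c3)[C@@H]2CO)cc1OC | intermediate
13 | (S)-(3,4-dimethoxyphenyl)[(3R,4S,5R)-4-(hydroxymethyl)-5-(3,4,5-trimethoxyphenyl)oxolan-3-yl]methanol | COc1ccc([C@@H](O)[C@H]2CO[C@@H](c3cc(OC)c(OC)c(OC)c3)[C@@H]2CO)cc1OC | target

**Totals.** Total step count: 4. Longest linear sequence: 4 steps (1 → 4 → 10 → 12 → 13).

**Steps most likely to fail**

Step 2 (proposed new method). The zwitterion 6 may collapse back to 4, or isomerise by hydride shift to an enal, faster than its oxygen adds to iminium ion 7. The secondary amine may also be consumed by N-allylation, and the reversible oxa-Michael addition may erode facial discrimination. The fallback uses known chemistry, sets out from 4 and comes back at 10. Knoevenagel condensation of 3,4,5-trimethoxybenzaldehyde with dimethyl malonate (piperidine, AcOH, toluene, reflux) gives dimethyl 2-[(3,4,5-trimethoxyphenyl)methylidene]propanedioate F1. The known palladium-catalysed [3+2] cycloaddition of vinyl oxiranes with doubly activated alkenes (Pd2(dba)3·CHCl3, a chiral bisphosphine of the SEGPHOS type in the enantiomeric form that leads to the required series, THF, 40 °C) should join 4 and F1 to dimethyl (2S,4R)-4-[1-(3,4-dimethoxyphenyl)ethenyl]-2-(3,4,5-trimethoxyphenyl)oxolane-3,3-dicarboxylate F2, again closing O1–C2 and C3–C4 in one operation. Krapcho demethoxycarbonylation (LiCl, H2O, DMSO, 150 °C) and equilibration with NaOMe in MeOH should give the all-trans monoester methyl (2R,3R,4S)-4-[1-(3,4-dimethoxyphenyl)ethenyl]-2-(3,4,5-trimethoxyphenyl)oxolane-3-carboxylate F3, and LiAlH4 in THF at 0 °C reduces F3 to 10.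

Step 4. Hydride delivery may show poor facial selectivity, or favour the other carbonyl face if the conformation about the C4–C7' bond departs from the Felkin and chelate pictures. The fallback sets out from 12 and comes back at 13. The epimeric carbinol (R)-(3,4-dimethoxyphenyl)[(3R,4S,5R)-4-(hydroxymethyl)-5-(3,4,5-trimethoxyphenyl)oxolan-3-yl]methanol F4, which reduction of 12 would then deliver, is not discarded but inverted. Mitsunobu esterification with an excess of 4-nitrobenzoic acid (PPh3, DIAD, THF, 0 °C to rt) acylates the primary hydroxyl and displaces the activated benzylic oxygen with inversion, which should give [(2R,3S,4R)-4-[(S)-(3,4-dimethoxyphenyl)(4-nitrobenzoyloxy)methyl]-2-(3,4,5-trimethoxyphenyl)oxolan-3-yl]methyl 4-nitrobenzoate F5. The trans relationship of the two arms should prevent their cyclisation to a bicyclic ether. Methanolysis of both esters (K2CO3, MeOH, rt) gives 13.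

Step 1. The hydroxyallylpalladium iodide 3 may close at the far allyl terminus (5-endo) to a 2,5-dihydrofuran, and the product epoxide may be re-ionised and isomerised by the catalyst on prolonged heating. The fallback sets out from 1 and comes back at 4. Iodine–magnesium exchange of 1 (i-PrMgCl·LiCl, THF, −20 °C) and acylation with N-methoxy-N-methylacrylamide, followed by a quench into cold aqueous HCl so that the released amine does not add to the enone, gives 1-(3,4-dimethoxyphenyl)prop-2-en-1-one F6. Weitz–Scheffer epoxidation (H2O2, NaOH, MeOH, 0 °C) gives (3,4-dimethoxyphenyl)(oxiran-2-yl)methanone F7 as the racemate, and Wittig methylenation (Ph3PCH3Br, KOt-Bu, THF, 0 °C) converts F7 into 4.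

**Further compounds**

F1 | step 2 | dimethyl 2-[(3,4,5-trimethoxyphenyl)methylidene]propanedioate | COC(=O)C(=Cc1cc(OC)c(OC)c(OC)c1)C(=O)OC
F2 | step 2 | dimethyl (2S,4R)-4-[1-(3,4-dimethoxyphenyl)ethenyl]-2-(3,4,5-trimethoxyphenyl)oxolane-3,3-dicarboxylate | COc1ccc(C(=C)[C@H]2CO[C@@H](c3cc(OC)c(OC)c(OC)c3)C2(C(=O)OC)C(=O)OC)cc1OC
F3 | step 2 | methyl (2R,3R,4S)-4-[1-(3,4-dimethoxyphenyl)ethenyl]-2-(3,4,5-trimethoxyphenyl)oxolane-3-carboxylate | COc1ccc(C(=C)[C@H]2CO[C@@H](c3cc(OC)c(OC)c(OC)c3)[C@@H]2C(=O)OC)cc1OC
F4 | step 4 | (R)-(3,4-dimethoxyphenyl)[(3R,4S,5R)-4-(hydroxymethyl)-5-(3,4,5-trimethoxyphenyl)oxolan-3-yl]methanol | COc1ccc([C@H](O)[C@H]2CO[C@@H](c3cc(OC)c(OC)c(OC)c3)[C@@H]2CO)cc1OC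
F5 | step 4 | [(2R,3S,4R)-4-[(S)-(3,4-dimethoxyphenyl)(4-nitrobenzoyloxy)methyl]-2-(3,4,5-trimethoxyphenyl)oxolan-3-yl]methyl 4-nitrobenzoate | COc1ccc([C@@H](OC(=O)c2ccc(cc2)[N+](=O)[O-])[C@H]2CO[C@@H](c3cc(OC)c(OC)c(OC)c3)[C@@H]2COC(=O)c2ccc(cc2)[N+](=O)[O-])cc1OC
F6 | step 1 | 1-(3,4-dimethoxyphenyl)prop-2-en-1-one | COc1ccc(C(=O)C=C)cc1OC
F7 | step 1 | (3,4-dimethoxyphenyl)(oxiran-2-yl)methanone (racemic) | COc1ccc(C(=O)C2CO2)cc1OC
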